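**Plan**
- Numbering: the heptane chain runs from C1 (benzylic CH2 on the guaiacyl ring) to C7 (benzylic CH2 on the catechol ring); the target is the (3R,5S) syn-diacetate.
- Enabling feature: C1 is benzylic and stands 1,5 to the C5 oxygen, so C1–C5 plus that oxygen can be written as a tetrahydropyran ring. C3 is then the ring C4 carbinol, and the benzylic C1–O bond of this ring is cleaved reductively at the end.
- Retrosynthetic cuts, in order: aryl acetates (back to a pentol); C1–H back to the ring C1–O bond; C1–C2 and C5–O together ([4+2]) to O-benzylvanillin and a 2-silyloxy diene; the diene C4=C5 bond (Wittig) back to dihydrocaffeic acid.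
- Forward order: the C2–C7 diene arm is built linearly, the pyran ring closes in one cycloaddition, the ring ketone is unmasked and reduced, the ring is opened together with global debenzylation, and the acetates are adjusted last.
- Stereochemistry: a chiral CrCl Schiff-base complex selects the aldehyde face and the endo mode relays this to C5 (S). Equatorial hydride delivery to the cis-2,6-pyranone gives the axial alcohol, which is C3 (R) and syn to the C5 oxygen. The C1 centre is sacrificial.

Key step: step 5

Assumption: the sense of induction of the chromium complex is assigned by analogy with its usual behaviour toward simple aldehydes, which points to the ligand from (1S,2R)-1-amino-2-indanol for the (2S,6S) adduct. Should the first run show the opposite sense, the enantiomeric aminoindanol is used with no other change.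

**Route**

Step 1
Reactants: 1 3-(3,4-dihydroxyphenyl)propanoic acid
Product: 2 benzyl 3-[3,4-bis(benzyloxy)phenyl]propanoate
Conditions: BnBr (3.5 equiv), K2CO3, DMF, 60 °C, under argon
Reagents that add atoms: benzyl bromide, BrCc1ccccc1
Why: Williamson-type SN2 alkylation of the carboxylate and both phenoxides should protect all three acidic sites in one operation with groups that later leave by hydrogenolysis.

Step 2
Reactants: 2 benzyl 3-[3,4-bis(benzyloxy)phenyl]propanoate
Product: 3 3-[3,4-bis(benzyloxy)phenyl]propanal
Conditions: i-Bu2AlH (1.1 equiv), CH2Cl2, −78 °C; MeOH, then aq. potassium sodium tartrate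
Reagents that add atoms: none
Why: Partial ester reduction with i-Bu2AlH should stop at the aldehyde because the tetrahedral aluminium hemiacetal persists at −78 °C until work-up; the aryl benzyl ethers are inert.

Step 3
Reactants: 3 3-[3,4-bis(benzyloxy)phenyl]propanal; 4 1-(triphenylphosphoranylidene)propan-2-one
Product: 5 (3E)-6-[3,4-bis(benzyloxy)phenyl]hex-3-en-2-one
Conditions: CH2Cl2, reflux
Reagents that add atoms: none
Why: Wittig olefination with a stabilised acyl ylide should give the E-enone selectively through the thermodynamically favoured oxaphosphetane.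

Step 4
Reactants: 5 (3E)-6-[3,4-bis(benzyloxy)phenyl]hex-3-en-2-one
Product: 6 triethyl{[(3E)-6-[3,4-bis(benzyloxy)phenyl]hexa-1,3-dien-2-yl]oxy}silane
Conditions: Et3SiOTf (1.2 equiv), Et3N (2 equiv), Et2O, 0 °C; used crude after non-aqueous work-up
Reagents that add atoms: triethylsilyl trifluoromethanesulfonate, CC[Si](CC)(CC)OS(=O)(=O)C(F)(F)F
Why: Soft enolisation (O-silylation of the enone, then kinetic deprotonation of the methyl group by the amine) should give the cross-conjugated 2-silyloxy diene with the E-alkene untouched.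

Step 5
Reactants: 6 triethyl{[(3E)-6-[3,4-bis(benzyloxy)phenyl]hexa-1,3-dien-2-yl]oxy}silane; 7 4-(benzyloxy)-3-methoxybenzaldehyde
Product: 8 (2S,6S)-2-[4-(benzyloxy)-3-methoxyphenyl]-6-{2-[3,4-bis(benzyloxy)phenyl]ethyl}-4-[(triethylsilyl)oxy]-3,6-dihydro-2H-pyran (2,6-cis)
Conditions: CrCl(C27H29NO2) (5–10 mol%; trivalent chromium; C27H29NO2 = dianion of the Schiff base from 3-(1-adamantyl)-2-hydroxy-5-methylbenzaldehyde and (1S,2R)-1-amino-2-indanol), powdered 4 Å molecular sieves, acetone (minimum volume), rt; filtration and chromatography on Et3N-deactivated silica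
Reagents that add atoms: none
Why: The chromium centre binds the aldehyde oxygen of 7, and the CH2 terminus of 6 (the only nucleophilic diene terminus, since the 2-silyloxy group polarises the diene) adds to the carbonyl carbon while the carbonyl oxygen closes onto the alkyl-bearing terminus in a concerted, asynchronous [4+2] cycloaddition that forms C1–C2 and C5–O. The closest known reaction type is the asymmetric hetero-Diels–Alder reaction of 2-silyloxy-1,3-dienes with aldehydes under tridentate Schiff-base CrCl catalysis, which delivers cis-2,6-disubstituted 4-silyloxy-dihydropyrans. The six-membered oxygen ring closes in cycloaddition mode, suprafacially on both components, with no separate cyclisation event. The C1 centre (pyran C2, S) is fixed by the ligand, which shields one face of the bound aldehyde, and the C5 centre (pyran C6, S) follows from the endo transition state together with the E geometry of the diene, hence the cis relationship. The step needs regio-, endo- and enantiofacial selectivity and must avoid an open Mukaiyama aldol pathway; the silyloxy group secures the first, the rigid tridentate ligand the other two, and the non-enolisable aldehyde and the sieves keep the diene from being consumed by proton transfer or hydrolysis. Only the C5 configuration has to last, because C1 later becomes a methylene.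

Step 6
Reactants: 8 (2S,6S)-2-[4-(benzyloxy)-3-methoxyphenyl]-6-{2-[3,4-bis(benzyloxy)phenyl]ethyl}-4-[(triethylsilyl)oxy]-3,6-dihydro-2H-pyran
Product: 9 (2S,6S)-2-[4-(benzyloxy)-3-methoxyphenyl]-6-{2-[3,4-bis(benzyloxy)phenyl]ethyl}tetrahydro-4H-pyran-4-one (2,6-cis)
Conditions: Bu4NF (1.1 equiv), AcOH (1.2 equiv), THF, 0 °C
Reagents that add atoms: none
Why: Fluoride cleavage of the silyl enol ether, buffered with AcOH so that the enolate is protonated at once, should unmask the ketone without retro-oxa-Michael opening of the β-alkoxy ketone and without touching either stereocentre.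

Step 7
Reactants: 9 (2S,6S)-2-[4-(benzyloxy)-3-methoxyphenyl]-6-{2-[3,4-bis(benzyloxy)phenyl]ethyl}tetrahydro-4H-pyran-4-one
Product: 10 (2S,4S,6S)-2-[4-(benzyloxy)-3-methoxyphenyl]-6-{2-[3,4-bis(benzyloxy)phenyl]ethyl}tetrahydro-2H-pyran-4-ol (4-OH axial, trans to both ring substituents)
Conditions: LiBH(s-Bu)3 (1.2 equiv), THF, −78 °C; then H2O
Reagents that add atoms: none
Why: Reduction with a bulky trialkylborohydride should attack the chair with both substituents equatorial along the equatorial trajectory, giving the axial (4S) alcohol, which is the arrangement that places the C3 and C5 oxygens syn in the open chain.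

Step 8
Reactants: 10 (2S,4S,6S)-2-[4-(benzyloxy)-3-methoxyphenyl]-6-{2-[3,4-bis(benzyloxy)phenyl]ethyl}tetrahydro-2H-pyran-4-ol
Product: 11 (3R,5S)-7-(3,4-dihydroxyphenyl)-1-(4-hydroxy-3-methoxyphenyl)heptane-3,5-diol
Conditions: H2 (4 atm), Pd(OH)2/C, MeOH–AcOH (10:1), rt
Reagents that add atoms: none
Why: Catalytic hydrogenolysis of benzylic C–O bonds should remove the three O-benzyl groups and then cleave the ring C1–O bond, which the freed para-hydroxyl activates as in guaiacyl-substituted cyclic ether lignans; the non-benzylic C5–O bond and both carbinol centres are untouched.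

Step 9
Reactants: 11 (3R,5S)-7-(3,4-dihydroxyphenyl)-1-(4-hydroxy-3-methoxyphenyl)heptane-3,5-diol
Product: 12 (3R,5S)-1-[4-(acetyloxy)-3-methoxyphenyl]-7-[3,4-bis(acetyloxy)phenyl]heptane-3,5-diyl diacetate
Conditions: Ac2O (excess), pyridine, DMAP (cat.), CH2Cl2, rt
Reagents that add atoms: acetic anhydride, CC(=O)OC(C)=O
Why: DMAP-catalysed acylation should esterify all three phenols and both secondary alcohols, with no bond to a stereocentre being broken.

Step 10
Reactants: 12 (3R,5S)-1-[4-(acetyloxy)-3-methoxyphenyl]-7-[3,4-bis(acetyloxy)phenyl]heptane-3,5-diyl diacetate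
Product: 13 (3R,5S)-7-(3,4-dihydroxyphenyl)-1-(4-hydroxy-3-methoxyphenyl)heptane-3,5-diyl diacetate
Conditions: N2H4·H2O (3.3 equiv), THF, 0 °C to rt, under argon
Reagents that add atoms: none
Why: Chemoselective hydrazinolysis of aryl esters should remove the three phenolic acetates, because phenoxide is a far better leaving group than a secondary alkoxide, leaving the two alkyl acetates in place.

**Compound list**
1 | 3-(3,4-dihydroxyphenyl)propanoic acid | O=C(O)CCc1ccc(O)c(O)c1 | starting material
2 | benzyl 3-[3,4-bis(benzyloxy)phenyl]propanoate | O=C(CCc1ccc(OCc2ccccc2)c(OCc2ccccc2)c1)OCc1ccccc1 | intermediate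
3 | 3-[3,4-bis(benzyloxy)phenyl]propanal | O=CCCc1ccc(OCc2ccccc2)c(OCc2ccccc2)c1 | intermediate
4 | 1-(triphenylphosphoranylidene)propan-2-one | CC(=O)C=P(c1ccccc1)(c1ccccc1)c1ccccc1 | starting material
5 | (3E)-6-[3,4-bis(benzyloxy)phenyl]hex-3-en-2-one | CC(=O)/C=C/CCc1ccc(OCc2ccccc2)c(OCc2ccccc2)c1 | intermediate
6 | triethyl{[(3E)-6-[3,4-bis(benzyloxy)phenyl]hexa-1,3-dien-2-yl]oxy}silane | C=C(O[Si](CC)(CC)CC)/C=C/CCc1ccc(OCc2ccccc2)c(OCc2ccccc2)c1 | intermediate
7 | 4-(benzyloxy)-3-methoxybenzaldehyde | COc1cc(C=O)ccc1OCc1ccccc1 | starting material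
8 | (2S,6S)-2-[4-(benzyloxy)-3-methoxyphenyl]-6-{2-[3,4-bis(benzyloxy)phenyl]ethyl}-4-[(triethylsilyl)oxy]-3,6-dihydro-2H-pyran | CC[Si](CC)(CC)OC1=C[C@H](CCc2ccc(OCc3ccccc3)c(OCc3ccccc3)c2)O[C@H](c2ccc(OCc3ccccc3)c(OC)c2)C1 | intermediate
9 | (2S,6S)-2-[4-(benzyloxy)-3-methoxyphenyl]-6-{2-[3,4-bis(benzyloxy)phenyl]ethyl}tetrahydro-4H-pyran-4-one | O=C1C[C@H](CCc2ccc(OCc3ccccc3)c(OCc3ccccc3)c2)O[C@H](c2ccc(OCc3ccccc3)c(OC)c2)C1 | intermediate
10 | (2S,4S,6S)-2-[4-(benzyloxy)-3-methoxyphenyl]-6-{2-[3,4-bis(benzyloxy)phenyl]ethyl}tetrahydro-2H-pyran-4-ol | O[C@H]1C[C@H](CCc2ccc(OCc3ccccc3)c(OCc3ccccc3)c2)O[C@H](c2ccc(OCc3ccccc3)c(OC)c2)C1 | intermediate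
11 | (3R,5S)-7-(3,4-dihydroxyphenyl)-1-(4-hydroxy-3-methoxyphenyl)heptane-3,5-diol | COc1cc(CC[C@H](C[C@H](CCc2ccc(O)c(O)c2)O)O)ccc1O | intermediate
12 | (3R,5S)-1-[4-(acetyloxy)-3-methoxyphenyl]-7-[3,4-bis(acetyloxy)phenyl]heptane-3,5-diyl diacetate | COc1cc(CC[C@H](C[C@H](CCc2ccc(OC(C)=O)c(OC(C)=O)c2)OC(C)=O)OC(C)=O)ccc1OC(C)=O | intermediate
13 | (3R,5S)-7-(3,4-dihydroxyphenyl)-1-(4-hydroxy-3-methoxyphenyl)heptane-3,5-diyl diacetate | COc1cc(CC[C@H](C[C@H](CCc2ccc(O)c(O)c2)OC(C)=O)OC(C)=O)ccc1O | target

**Step count**
Total steps: 10. Longest linear sequence: 10 steps (1 to 13); 4 and 7 are purchased.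

**Steps most likely to fail**

Step 5. The para-alkoxy group lowers the electrophilicity of the aldehyde, so the cycloaddition may be slow; diene hydrolysis or an open aldol pathway could then erode conversion and enantioselectivity. The fallback forms the same two bonds stepwise, setting out from 5 (with 7 as partner) and returning at 9. Enolisation of 5 with (+)-Ipc2BCl and Et3N in Et2O, addition of 7 at −78 °C and buffered H2O2 work-up should give the aldol (1S,4E)-1-[4-(benzyloxy)-3-methoxyphenyl]-7-[3,4-bis(benzyloxy)phenyl]-1-hydroxyhept-4-en-3-one F1; the (+)-reagent is the antipode expected to direct a methyl ketone enolate to the si face of the aldehyde. A reversible 6-endo oxa-Michael addition under mild base (KOt-Bu, 10 mol%, THF, −20 °C; acid is avoided because the electron-rich benzylic carbinol could ionise) should then settle on the diequatorial cis ketone 9. Here C1 is set by the boron reagent and C5 by thermodynamic control; the enantioselectivity is expected to be lower than in the cycloaddition, so 9 may need enrichment by crystallisation.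

Step 8. Once the benzyl ethers are gone, cleavage of the cyclic benzylic C1–O bond may stall, since a 2-aryl tetrahydropyran is hydrogenolysed more slowly than an O-benzyl group, leaving ring-closed phenolic material. The fallback sets out from 10 and returns at 13. Ionic hydrogenation (Et3SiH, BF3·OEt2, CH2Cl2, −40 to 0 °C) should ionise the para-alkoxybenzylic C1–O bond and reduce the cation to (3R,5S)-1-[4-(benzyloxy)-3-methoxyphenyl]-7-[3,4-bis(benzyloxy)phenyl]heptane-3,5-diol F2. Acetylation (Ac2O, pyridine, DMAP) should give (3R,5S)-1-[4-(benzyloxy)-3-methoxyphenyl]-7-[3,4-bis(benzyloxy)phenyl]heptane-3,5-diyl diacetate F3, and ordinary debenzylation (H2, Pd/C, EtOAc, rt) should then give 13 directly. This detour also removes the need to distinguish aryl from alkyl acetates.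

Step 2. The aluminium hemiacetal may collapse before the quench, leading to over-reduction to the primary alcohol and a mixture of oxidation levels. The fallback sets out from 2 and returns at 3: full reduction with LiAlH4 (THF, 0 °C) should give 3-[3,4-bis(benzyloxy)phenyl]propan-1-ol F4, and oxidation with Dess–Martin periodinane (CH2Cl2, NaHCO3, rt) should return aldehyde 3.

**Further compounds**
F1 | step 5 | (1S,4E)-1-[4-(benzyloxy)-3-methoxyphenyl]-7-[3,4-bis(benzyloxy)phenyl]-1-hydroxyhept-4-en-3-one | COc1cc([C@@H](O)CC(=O)/C=C/CCc2ccc(OCc3ccccc3)c(OCc3ccccc3)c2)ccc1OCc1ccccc1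
F2 | step 8 | (3R,5S)-1-[4-(benzyloxy)-3-methoxyphenyl]-7-[3,4-bis(benzyloxy)phenyl]heptane-3,5-diol | COc1cc(CC[C@H](C[C@H](CCc2ccc(OCc3ccccc3)c(OCc3ccccc3)c2)O)O)ccc1OCc1ccccc1
F3 | step 8 | (3R,5S)-1-[4-(benzyloxy)-3-methoxyphenyl]-7-[3,4-bis(benzyloxy)phenyl]heptane-3,5-diyl diacetate | COc1cc(CC[C@H](C[C@H](CCc2ccc(OCc3ccccc3)c(OCc3ccccc3)c2)OC(C)=O)OC(C)=O)ccc1OCc1ccccc1
F4 | step 2 | 3-[3,4-bis(benzyloxy)phenyl]propan-1-ol | OCCCc1ccc(OCc2ccccc2)c(OCc2ccccc2)c1
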